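The constants are made up; the run is a simulation.

Count the catalyst that outlives the impurity before counting its turnovers.

| setting | summer | dusk | dawn |
|---|---|---|---|
| substrate | 0.035 M | 0.035 M | 0.035 M |
| free catalyst | 0.35 mM | 0.35 mM | 0.35 mM |
| impurity | 290 µM | 120 µM | 46 µM |
| time | 1.5 min | 1.5 min | 1.5 min |

    free catalyst + impurity → spent catalyst (k1 = 33000 /M/s)
    catalyst intermediate A → catalyst intermediate B (k2 = 1.6 /s)
    substrate + free catalyst ⇌ catalyst intermediate A (K3 = 50 /M, k3 = 290 /M/s)
    catalyst intermediate B ⇌ free catalyst + target (K4 = 0.086 M, k4 = 0.67 /s)
    target ⇌ isomer of the product (K5 = 1.5, k5 = 0.0011 /s)

* which of the two there is more of at the end, summer (isomer of the product / target)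
* which of the two there is more of at the end, dusk (isomer of the product / target)
* which of the two there is more of at the end, dawn (isomer of the product / target)
* target at the end, in percent of the substrate charged, summer
* target at the end, in percent of the substrate charged, dusk
* target at the end, in percent of the substrate charged, dawn

1. I followed one working catalyst round its cycle, with substrate held at its charge s. Adding the mean waits as free catalyst, catalyst intermediate A and catalyst intermediate B, with the way back to substrate counted, gave a round time τ of 2.57 s, a turnover frequency of 0.389 /s.

2. Each impurity molecule meets free catalyst at 11.6 /s, faster than the catalyst turns over. So I treated this as an early one-for-one titration: with catalyst charge c and impurity charge y, c − y survives. The zero of my scale is y = c.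

3. For summer, with time t, (c − y)·t/(τ·s) came to 6.00%. This is the turnover budget B, the part of the substrate charge that the surviving catalyst can turn over in the time. Dusk gave 23.0% and dawn 30.4%.

4. One number was not enough, because B counts target and isomer together. The forward half-life of target by isomerisation, 11 min, is longer than the time, so I expected isomer near 4.95% of the product, with target ahead in all three flasks. That put target at 5.70% in summer, 21.9% at dusk and 28.9% at dawn. I took the last two as high, since B holds substrate at its charge.

5. The forecast named target, target and target for summer, dusk and dawn, with target at 6%, 21% and 27%, lower than mine at dusk and dawn. Its ground began: “impurity rapidly and irreversibly titrates the catalyst”.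

6. The simulation gave target, target and target, with target at 5.86%, 21.1% and 27.5%, and isomer at 0.298%, 1.04% and 1.36%.

7. The difference in impurity concentration is the main reason for summer's gap to dawn: target in summer stood at 5.86%, and with that difference taken away it stood at 27.5%. Summer's target and isomer stood against a budget of 6.00%. A dusk flask charged with 8.8 × 10⁻⁴ M of free catalyst has a budget of 75.9%. That flask kept 33.6% of its substrate and held 3.21% of isomer and 61.8% of target.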